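The pyranone ring is disconnected at O1–C8a and C3–C4 (chromanone numbering). The key step exploits two features: C3 is flanked by the C4 carbonyl and C2, and O1 and C4 sit ortho on ring A. With a temporary allyl carboxylate on C3, one pot does the work: the enolate of an allyl arylacetate (ring B) is C-acylated by a 2-fluoro-4-silyloxybenzoyl chloride (C3–C4), the β-keto ester enolate is hydroxymethylated with formaldehyde (C2), and the alkoxide closes the ring by SNAr at C8a, activated by the new ortho ketone (O1–C8a). Palladium-catalysed decarboxylative asymmetric protonation then removes the ester and sets the base-labile C3 stereocentre last.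

Key step: step 8

Remark: the target is (3S). The absolute sense of the protonation in step 9 is ligand-controlled, so the ligand enantiomer that gives the 3S series is to be established in a pilot run.

Step 1
Reactants: 1 2-fluoro-4-hydroxybenzoic acid
Product: 3 2-fluoro-4-(triisopropylsilyloxy)benzoic acid, via bis-silylated ester 2 (not isolated)
Conditions: TIPSCl (2.3 equiv), imidazole (5 equiv), DMF, rt; then K2CO3 (1.1 equiv), THF/MeOH/H2O, 0 °C to rt; aq. citric acid to pH 4
Reagents that add atoms: chlorotriisopropylsilane (TIPSCl), CC(C)[Si](Cl)(C(C)C)C(C)C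
Why: Imidazole-promoted silylation of both OH groups followed by mild basic hydrolysis of the far more labile silyl ester (selective silyl ester cleavage) should leave the aryl silyl ether and the free acid.

Step 2
Reactants: 3 2-fluoro-4-(triisopropylsilyloxy)benzoic acid
Product: 4 2-fluoro-4-(triisopropylsilyloxy)benzoyl chloride
Conditions: (COCl)2 (1.3 equiv), DMF (cat.), CH2Cl2, 0 °C to rt; volatiles removed, used crude
Reagents that add atoms: oxalyl chloride, ClC(=O)C(=O)Cl
Why: Vilsmeier-type activation with oxalyl chloride/DMF gives the acid chloride under conditions that the aryl silyl ether and the aryl fluoride should tolerate.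

Step 3
Reactants: 5 5-bromo-2-hydroxy-4-methoxybenzaldehyde
Product: 6 5-bromo-4-methoxy-2-(triisopropylsilyloxy)benzaldehyde
Conditions: TIPSCl (1.3 equiv), imidazole (2.5 equiv), DMAP (cat.), DMF, rt
Reagents that add atoms: chlorotriisopropylsilane (TIPSCl), CC(C)[Si](Cl)(C(C)C)C(C)C
Why: O-Silylation masks the ring B phenol for the basic and organometallic steps that follow.

Step 4
Reactants: 6 5-bromo-4-methoxy-2-(triisopropylsilyloxy)benzaldehyde
Product: 7 4-methoxy-5-(3-methylbut-2-en-1-yl)-2-(triisopropylsilyloxy)benzaldehyde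
Conditions: tributyl(3-methylbut-2-en-1-yl)stannane (1.3 equiv), Pd(PPh3)4 (5 mol%), anhydrous DMF, 95 °C, degassed
Reagents that add atoms: tributyl(3-methylbut-2-en-1-yl)stannane, CC(C)=CC[Sn](CCCC)(CCCC)CCCC
Why: Stille coupling of the aryl bromide with the prenylstannane should install the linear 3-methylbut-2-enyl group under neutral, fluoride-free conditions that keep the silyl ether and the aldehyde.

Step 5
Reactants: 7 4-methoxy-5-(3-methylbut-2-en-1-yl)-2-(triisopropylsilyloxy)benzaldehyde
Product: 8 [5-methoxy-2-(2-methoxyethenyl)-4-(3-methylbut-2-en-1-yl)phenoxy]triisopropylsilane (E/Z mixture)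
Conditions: Ph3P(CH2OMe)Cl (1.5 equiv), NaN(SiMe3)2 (1.45 equiv), THF, 0 °C; then 7, 0 °C to rt
Reagents that add atoms: (methoxymethyl)triphenylphosphonium chloride, COC[P+](c1ccccc1)(c1ccccc1)c1ccccc1.[Cl-]
Why: Wittig methoxymethylenation homologates the aldehyde by one carbon to the enol ether, whose double-bond geometry is of no consequence.

Step 6
Reactants: 8 [5-methoxy-2-(2-methoxyethenyl)-4-(3-methylbut-2-en-1-yl)phenoxy]triisopropylsilane
Product: 9 methyl 2-[4-methoxy-5-(3-methylbut-2-en-1-yl)-2-(triisopropylsilyloxy)phenyl]acetate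
Conditions: [C5H5NH][CrO3Cl] (pyridinium chlorochromate, 2 equiv), NaOAc, 4 Å MS, CH2Cl2, rt
Reagents that add atoms: pyridinium chlorochromate [C5H5NH][CrO3Cl], [O-][Cr](=O)(=O)Cl.c1cc[nH+]cc1
Why: Chlorochromate oxidation of an enol ether gives the ester at the oxygen-bearing carbon directly, so no free arylacetaldehyde is handled, and the trisubstituted prenyl alkene should not be attacked at room temperature.

Step 7
Reactants: 9 methyl 2-[4-methoxy-5-(3-methylbut-2-en-1-yl)-2-(triisopropylsilyloxy)phenyl]acetate
Product: 10 allyl 2-[4-methoxy-5-(3-methylbut-2-en-1-yl)-2-(triisopropylsilyloxy)phenyl]acetate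
Conditions: allyl alcohol (solvent), Ti(OiPr)4 (20 mol%), 85 °C, methanol distilled off
Reagents that add atoms: allyl alcohol, C=CCO
Why: Titanate-catalysed transesterification exchanges methyl for allyl under neutral conditions, driven by removal of methanol, without touching the silyl ether.

Step 8
Reactants: 10 allyl 2-[4-methoxy-5-(3-methylbut-2-en-1-yl)-2-(triisopropylsilyloxy)phenyl]acetate; 4 2-fluoro-4-(triisopropylsilyloxy)benzoyl chloride
Product: 13 allyl 3-[4-methoxy-5-(3-methylbut-2-en-1-yl)-2-(triisopropylsilyloxy)phenyl]-4-oxo-7-(triisopropylsilyloxy)chromane-3-carboxylate (racemic), via keto ester enolate 11 (not isolated), via hydroxymethyl alkoxide 12 (not isolated)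
Conditions: LiN(SiMe3)2 (2.1 equiv), THF, −78 °C; 4 (1.05 equiv), −78 to −20 °C; paraformaldehyde (3 equiv), DMPU, −20 to 40 °C; aq. NH4Cl
Reagents that add atoms: formaldehyde (from paraformaldehyde), C=O
Why: The ester enolate of 10 is C-acylated by acid chloride 4 (crossed Claisen acylation, the second equivalent of base storing the product as chelated enolate 11), 11 adds to formaldehyde (aldol hydroxymethylation) to give alkoxide 12, and 12 displaces fluoride at C8a through a Meisenheimer complex stabilised by the C4 ketone that the first event has just installed (intramolecular SNAr). The closest known reaction types are the acylation/SNAr annulations that give chromones and 4-quinolones from 2-fluorobenzoyl chlorides and the hydroxymethylation of 2-substituted β-keto esters, here telescoped in one flask. The one ring formed, the pyranone ring (O1, C2, C3, C4, C4a, C8a), closes at O1–C8a by a 6-exo-trig-type addition–elimination, C3–C4 and C2–C3 having been made intermolecularly just before. The new quaternary C3 stereocentre is deliberately formed racemic, because step 9 erases and resets it. The step needs C- over O-acylation (lithium enolate, acid chloride, −78 °C), cyclisation over retro-aldol loss of formaldehyde (the aldol is reversible, the SNAr is not, and a quaternary C3 cannot dehydrate) and a single substitution site (the only fluorine is ortho to the new ketone and the silyloxy group is meta to it, so it does not deactivate that carbon). The temperature is held at or below 40 °C so that ester-enolate Claisen or Carroll rearrangement of the allyl ester and silyl transfer from the ring B silyl ether to the alkoxide should not compete.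

Step 9
Reactants: 13 allyl 3-[4-methoxy-5-(3-methylbut-2-en-1-yl)-2-(triisopropylsilyloxy)phenyl]-4-oxo-7-(triisopropylsilyloxy)chromane-3-carboxylate (racemic)
Product: 14 (3S)-3-[4-methoxy-5-(3-methylbut-2-en-1-yl)-2-(triisopropylsilyloxy)phenyl]-7-(triisopropylsilyloxy)chroman-4-one
Conditions: Pd(OAc)2 (10 mol%), t-BuPHOX (12.5 mol%; ligand enantiomer chosen for 3S), Meldrum's acid (2.5 equiv), 1,4-dioxane, 40 °C
Reagents that add atoms: none
Why: Pd-catalysed decarboxylative asymmetric protonation: zerovalent palladium formed in the flask ionises the allyl ester, CO2 is lost, and the PHOX-bound palladium enolate is protonated by Meldrum's acid (which also takes up the allyl group) on the face dictated by the ligand and reinforced by the bulky ortho silyloxy group of ring B, so C3 is set without the α-aryl ketone ever meeting base.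

Step 10
Reactants: 14 (3S)-3-[4-methoxy-5-(3-methylbut-2-en-1-yl)-2-(triisopropylsilyloxy)phenyl]-7-(triisopropylsilyloxy)chroman-4-one
Product: 15 (3S)-7-hydroxy-3-[2-hydroxy-4-methoxy-5-(3-methylbut-2-en-1-yl)phenyl]chroman-4-one (CNP0227207.1)
Conditions: HF·pyridine (excess), THF/pyridine, 0 °C to rt
Reagents that add atoms: none
Why: Fluoride cleavage of both aryl silyl ethers in an acidic, buffered medium (desilylation) should avoid the base-mediated enolisation that would racemise C3 and leaves the prenyl group untouched.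

Compound list

1 | 2-fluoro-4-hydroxybenzoic acid | OC(=O)c1ccc(O)cc1F | starting material
2 | triisopropylsilyl 2-fluoro-4-(triisopropylsilyloxy)benzoate | CC(C)[Si](C(C)C)(C(C)C)OC(=O)c1ccc(O[Si](C(C)C)(C(C)C)C(C)C)cc1F | intermediate
3 | 2-fluoro-4-(triisopropylsilyloxy)benzoic acid | OC(=O)c1ccc(O[Si](C(C)C)(C(C)C)C(C)C)cc1F | intermediate
4 | 2-fluoro-4-(triisopropylsilyloxy)benzoyl chloride | ClC(=O)c1ccc(O[Si](C(C)C)(C(C)C)C(C)C)cc1F | intermediate
5 | 5-bromo-2-hydroxy-4-methoxybenzaldehyde | COc1cc(O)c(C=O)cc1Br | starting material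
6 | 5-bromo-4-methoxy-2-(triisopropylsilyloxy)benzaldehyde | COc1cc(O[Si](C(C)C)(C(C)C)C(C)C)c(C=O)cc1Br | intermediate
7 | 4-methoxy-5-(3-methylbut-2-en-1-yl)-2-(triisopropylsilyloxy)benzaldehyde | COc1cc(O[Si](C(C)C)(C(C)C)C(C)C)c(C=O)cc1CC=C(C)C | intermediate
8 | [5-methoxy-2-(2-methoxyethenyl)-4-(3-methylbut-2-en-1-yl)phenoxy]triisopropylsilane (E/Z mixture) | COC=Cc1cc(CC=C(C)C)c(OC)cc1O[Si](C(C)C)(C(C)C)C(C)C | intermediate
9 | methyl 2-[4-methoxy-5-(3-methylbut-2-en-1-yl)-2-(triisopropylsilyloxy)phenyl]acetate | COC(=O)Cc1cc(CC=C(C)C)c(OC)cc1O[Si](C(C)C)(C(C)C)C(C)C | intermediate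
10 | allyl 2-[4-methoxy-5-(3-methylbut-2-en-1-yl)-2-(triisopropylsilyloxy)phenyl]acetate | C=CCOC(=O)Cc1cc(CC=C(C)C)c(OC)cc1O[Si](C(C)C)(C(C)C)C(C)C | intermediate
11 | allyl 3-[2-fluoro-4-(triisopropylsilyloxy)phenyl]-2-[4-methoxy-5-(3-methylbut-2-en-1-yl)-2-(triisopropylsilyloxy)phenyl]-3-oxopropanoate (present as its lithium enolate) | C=CCOC(=O)C(C(=O)c1ccc(O[Si](C(C)C)(C(C)C)C(C)C)cc1F)c1cc(CC=C(C)C)c(OC)cc1O[Si](C(C)C)(C(C)C)C(C)C | intermediate
12 | allyl 3-[2-fluoro-4-(triisopropylsilyloxy)phenyl]-2-(hydroxymethyl)-2-[4-methoxy-5-(3-methylbut-2-en-1-yl)-2-(triisopropylsilyloxy)phenyl]-3-oxopropanoate (present as its lithium alkoxide, racemic) | C=CCOC(=O)C(CO)(C(=O)c1ccc(O[Si](C(C)C)(C(C)C)C(C)C)cc1F)c1cc(CC=C(C)C)c(OC)cc1O[Si](C(C)C)(C(C)C)C(C)C | intermediate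
13 | allyl 3-[4-methoxy-5-(3-methylbut-2-en-1-yl)-2-(triisopropylsilyloxy)phenyl]-4-oxo-7-(triisopropylsilyloxy)chromane-3-carboxylate (racemic) | C=CCOC(=O)C1(c2cc(CC=C(C)C)c(OC)cc2O[Si](C(C)C)(C(C)C)C(C)C)COc2cc(O[Si](C(C)C)(C(C)C)C(C)C)ccc2C1=O | intermediate
14 | (3S)-3-[4-methoxy-5-(3-methylbut-2-en-1-yl)-2-(triisopropylsilyloxy)phenyl]-7-(triisopropylsilyloxy)chroman-4-one | COc1cc(O[Si](C(C)C)(C(C)C)C(C)C)c([C@H]2COc3cc(O[Si](C(C)C)(C(C)C)C(C)C)ccc3C2=O)cc1CC=C(C)C | intermediate
15 | (3S)-7-hydroxy-3-[2-hydroxy-4-methoxy-5-(3-methylbut-2-en-1-yl)phenyl]chroman-4-one | COc1cc(O)c([C@H]2COc3cc(O)ccc3C2=O)cc1CC=C(C)C | target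

Total step count: 10. Longest linear sequence: 8 (steps 3 to 10, from compound 5).

Three steps most likely to fail

First risk, the key step 8. The hindered, doubly stabilised enolate may add to formaldehyde only reversibly, and the lithium alkoxide may cyclise slowly, so that retro-aldol loss of formaldehyde, silyl transfer from the ring B silyl ether or retro-Claisen cleavage take over. The fallback for step 8 sets out from compounds 10 and 4 and comes back to the route at compound 14. It closes the ring at a tertiary instead of a quaternary carbon and sets C3 by dynamic kinetic resolution. Only the Claisen acylation is run (LiN(SiMe3)2, THF, −78 °C) and β-keto ester 11 is isolated. Pd(PPh3)4 with HCO2H/Et3N in THF removes the allyl ester with decarboxylation to give 1-[2-fluoro-4-(triisopropylsilyloxy)phenyl]-2-[4-methoxy-5-(3-methylbut-2-en-1-yl)-2-(triisopropylsilyloxy)phenyl]ethan-1-one F1. Hydroxymethylation and SNAr at this less hindered carbon (paraformaldehyde, K2CO3, MeCN) should give racemic 3-[4-methoxy-5-(3-methylbut-2-en-1-yl)-2-(triisopropylsilyloxy)phenyl]-7-(triisopropylsilyloxy)chroman-4-one F2. Asymmetric transfer hydrogenation with dynamic kinetic resolution (RuCl(p-cymene)[(S,S)-TsDPEN], HCO2H/Et3N) should give the cis alcohol (3S,4S)-3-[4-methoxy-5-(3-methylbut-2-en-1-yl)-2-(triisopropylsilyloxy)phenyl]-7-(triisopropylsilyloxy)chroman-4-ol F3. Dess–Martin oxidation of the carbinol (CH2Cl2, 0 °C, no added base) then returns to 14.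

Second risk, step 9. Facial selectivity in the protonation of the palladium enolate may be poor, because the ring B aryl group carries only one ortho substituent. The fallback for step 9 sets out from compound 14 of insufficient enantiomeric purity and comes back to the route at compound 14. It replaces protonation of a metal enolate by Brønsted-acid-catalysed protonation of a silyl enol ether. Soft enolisation (TMSOTf, Et3N, CH2Cl2, 0 °C) gives triisopropyl{[3-[4-methoxy-5-(3-methylbut-2-en-1-yl)-2-(triisopropylsilyloxy)phenyl]-4-(trimethylsilyloxy)-2H-chromen-7-yl]oxy}silane F4. This is protonated enantioselectively with a catalytic BINOL-derived N-triflyl thiophosphoramide and stoichiometric phenol in toluene at low temperature to return 14.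

Third risk, step 6. The chlorochromate may cleave the electron-rich styryl enol ether double bond, or oxidise the allylic positions of the prenyl group, instead of forming the ester. The fallback for step 6 sets out from compound 8 and comes back to the route at compound 10, so that compound 9 and step 7 are bypassed. It goes through the free aldehyde and acid. Mild hydrolysis (aqueous oxalic acid, THF) gives 2-[4-methoxy-5-(3-methylbut-2-en-1-yl)-2-(triisopropylsilyloxy)phenyl]acetaldehyde F5. Pinnick oxidation (NaClO2, NaH2PO4, large excess of 2-methylbut-2-ene, t-BuOH/H2O) gives 2-[4-methoxy-5-(3-methylbut-2-en-1-yl)-2-(triisopropylsilyloxy)phenyl]acetic acid F6. O-Alkylation with allyl bromide (KHCO3, DMF) gives 10.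

Further compounds

F1 | step 8 | 1-[2-fluoro-4-(triisopropylsilyloxy)phenyl]-2-[4-methoxy-5-(3-methylbut-2-en-1-yl)-2-(triisopropylsilyloxy)phenyl]ethan-1-one | COc1cc(O[Si](C(C)C)(C(C)C)C(C)C)c(CC(=O)c2ccc(O[Si](C(C)C)(C(C)C)C(C)C)cc2F)cc1CC=C(C)C
F2 | step 8 | racemic 3-[4-methoxy-5-(3-methylbut-2-en-1-yl)-2-(triisopropylsilyloxy)phenyl]-7-(triisopropylsilyloxy)chroman-4-one | COc1cc(O[Si](C(C)C)(C(C)C)C(C)C)c(C2COc3cc(O[Si](C(C)C)(C(C)C)C(C)C)ccc3C2=O)cc1CC=C(C)C
F3 | step 8 | (3S,4S)-3-[4-methoxy-5-(3-methylbut-2-en-1-yl)-2-(triisopropylsilyloxy)phenyl]-7-(triisopropylsilyloxy)chroman-4-ol | COc1cc(O[Si](C(C)C)(C(C)C)C(C)C)c([C@H]2COc3cc(O[Si](C(C)C)(C(C)C)C(C)C)ccc3[C@H]2O)cc1CC=C(C)C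
F4 | step 9 | triisopropyl{[3-[4-methoxy-5-(3-methylbut-2-en-1-yl)-2-(triisopropylsilyloxy)phenyl]-4-(trimethylsilyloxy)-2H-chromen-7-yl]oxy}silane | COc1cc(O[Si](C(C)C)(C(C)C)C(C)C)c(C2=C(O[Si](C)(C)C)c3ccc(O[Si](C(C)C)(C(C)C)C(C)C)cc3OC2)cc1CC=C(C)C
F5 | step 6 | 2-[4-methoxy-5-(3-methylbut-2-en-1-yl)-2-(triisopropylsilyloxy)phenyl]acetaldehyde | O=CCc1cc(CC=C(C)C)c(OC)cc1O[Si](C(C)C)(C(C)C)C(C)C
F6 | step 6 | 2-[4-methoxy-5-(3-methylbut-2-en-1-yl)-2-(triisopropylsilyloxy)phenyl]acetic acid | OC(=O)Cc1cc(CC=C(C)C)c(OC)cc1O[Si](C(C)C)(C(C)C)C(C)C
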